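**Plan**
- Retrosynthesis: cut C12–C13 (Suzuki coupling) and C11=C12 (boron olefination) back to a C11 aldehyde, then cut ring A at C1–C2 and C3=C4 in one operation to a ring-B keto acid and a two-carbon vinylphosphonium unit (C2–C3).
- Enabling feature: in ring A, C4 is a methyl-bearing sp2 carbon on quaternary C5 (a latent acetyl ketone) and C1 is a CH2 on C10 (a latent primary radical from a CH2CO2H arm). The two arms sit 1,4 across the C5–C10 bond, trans-diequatorial on ring B, so a C2 linchpin can join C1–C2 and C3=C4.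
- Forward order: ring B first (steps 1–15), ring A by radical-polar crossover annulation (step 16), butenolide side chain last (steps 17–19).
- Stereochemistry: C10 from an organocatalytic Michael addition; C9 and C5 by alkylation anti to the C10 arm on either side of a 1,3-enone transposition; C7/C8 by osmylation anti to the axial methyl groups; C6 by 8-OH-directed hydride delivery. The trans ring fusion follows from the trans C5/C10 arms, and the E-alkene from the chromium-mediated olefination.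

Key step: step 16

Remark: atoms are referred to by clerodane numbers (ring B = C5–C10, ring A = C1–C4 with C5/C10, C11 on C9, C18 = acetyl methyl); C1' is the carboxyl carbon lost as CO2. Compounds 5, 10 and 14 are epimeric at one centre that a later step removes, so that centre is left undefined in their SMILES.

**Step 1**
Reactants: 1 3-(benzyloxy)propanal; 2 (triphenylphosphoranylidene)acetaldehyde
Product: 3 (E)-5-(benzyloxy)pent-2-enal
Conditions: toluene, 80 °C
Reagents that add atoms: none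
Why: Wittig olefination with a formyl-stabilized ylide should give the E-enal selectively.

**Step 2**
Reactants: 3 (E)-5-(benzyloxy)pent-2-enal; 4 tert-butyl 3-oxobutanoate
Product: 6 (5R)-5-[2-(benzyloxy)ethyl]cyclohex-2-en-1-one, via Michael adduct 5 (not isolated)
Conditions: (R)-2-{bis[3,5-bis(trifluoromethyl)phenyl](trimethylsilyloxy)methyl}pyrrolidine (10 mol %), PhCO2H (10 mol %), toluene, rt; then TsOH·H2O (20 mol %), 80 °C
Reagents that add atoms: none
Why: Iminium-catalysed Michael addition of the β-ketoester to the enal, with the R-configured diarylprolinol silyl ether blocking one face of the (E)-iminium ion, should set the future C10 as R; acid then drives intramolecular aldol condensation, tert-butyl ester cleavage and decarboxylation (organocatalytic Michael/aldol cyclohexenone annulation).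

**Step 3**
Reactants: 6 (5R)-5-[2-(benzyloxy)ethyl]cyclohex-2-en-1-one
Product: 7 (5R,6R)-5-[2-(benzyloxy)ethyl]-6-methylcyclohex-2-en-1-one
Conditions: LDA, THF, −78 °C; MeI, −78 to −30 °C
Reagents that add atoms: iodomethane CI
Why: Kinetic α'-enolization of the enone and methylation anti to the adjacent C10 arm (ketone α-alkylation); this centre is reset in step 4, so its selectivity is not critical.

**Step 4**
Reactants: 7 (5R,6R)-5-[2-(benzyloxy)ethyl]-6-methylcyclohex-2-en-1-one
Product: 9 (5R,6S)-5-[2-(benzyloxy)ethyl]-6-(dimethoxymethyl)-6-methylcyclohex-2-en-1-one, via silyl dienol ether 8 (not isolated)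
Conditions: LDA, TMSCl, THF, −78 °C; then HC(OMe)3, TMSOTf (10 mol %), CH2Cl2, −78 °C
Reagents that add atoms: trimethyl orthoformate COC(OC)OC; chlorotrimethylsilane C[Si](C)(C)Cl (its atoms stay only in intermediate 8)
Why: Mukaiyama-type alkylation of the 2-silyloxydiene by the dimethoxycarbenium ion should form quaternary C9 at the siloxy-bearing terminus, the electrophile entering anti to the vicinal C10 arm so that C11 is trans and the methyl cis to that arm.

**Step 5**
Reactants: 9 (5R,6S)-5-[2-(benzyloxy)ethyl]-6-(dimethoxymethyl)-6-methylcyclohex-2-en-1-one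
Product: 10 (5R,6R)-5-[2-(benzyloxy)ethyl]-6-(dimethoxymethyl)-1,6-dimethylcyclohex-2-en-1-ol (C1 epimers)
Conditions: MeLi, Et2O, −78 °C; H2O
Reagents that add atoms: methyllithium [Li]C
Why: 1,2-Addition of the hard organolithium to the enone carbonyl, which has no enolizable α-hydrogen on its quaternary neighbour; the new carbinol centre is destroyed in step 6.

**Step 6**
Reactants: 10 (5R,6R)-5-[2-(benzyloxy)ethyl]-6-(dimethoxymethyl)-1,6-dimethylcyclohex-2-en-1-ol
Product: 11 (4R,5S)-5-[2-(benzyloxy)ethyl]-4-(dimethoxymethyl)-3,4-dimethylcyclohex-2-en-1-one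
Conditions: IBX, DMSO, 55 °C
Reagents that add atoms: none
Why: Oxidative 1,3-transposition of the tertiary allylic alcohol (Dauben–Babler-type rearrangement, here with IBX) should move the oxygen to C6 and leave the C7=C8 enone carrying the C8 methyl; no stereocentre is formed.

**Step 7**
Reactants: 11 (4R,5S)-5-[2-(benzyloxy)ethyl]-4-(dimethoxymethyl)-3,4-dimethylcyclohex-2-en-1-one
Product: 12 (4R,5S,6S)-5-[2-(benzyloxy)ethyl]-4-(dimethoxymethyl)-3,4,6-trimethylcyclohex-2-en-1-one
Conditions: LDA, THF, −78 °C; MeI, −78 to −30 °C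
Reagents that add atoms: iodomethane CI
Why: Kinetic α'-enolization at C5 (cross-conjugated, not the γ-methyl) and methylation anti to the C10 arm; this centre is reset in step 8.

**Step 8**
Reactants: 12 (4R,5S,6S)-5-[2-(benzyloxy)ethyl]-4-(dimethoxymethyl)-3,4,6-trimethylcyclohex-2-en-1-one; 13 acetaldehyde
Product: 14 (4R,5R,6R)-5-[2-(benzyloxy)ethyl]-4-(dimethoxymethyl)-6-(1-hydroxyethyl)-3,4,6-trimethylcyclohex-2-en-1-one (carbinol epimers)
Conditions: LDA, THF, −78 °C; 13, −78 °C; AcOH quench at −78 °C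
Reagents that add atoms: none
Why: Aldol addition of the tetrasubstituted α'-enolate creates quaternary C5; attack on the face anti to the C10 arm and to the pseudoaxial C9 methyl should place the two-carbon unit trans to C1 and the methyl cis, and the cold acidic quench suppresses retro-aldol cleavage.

**Step 9**
Reactants: 14 (4R,5R,6R)-5-[2-(benzyloxy)ethyl]-4-(dimethoxymethyl)-6-(1-hydroxyethyl)-3,4,6-trimethylcyclohex-2-en-1-one
Product: 15 (4R,5R,6R)-6-acetyl-5-[2-(benzyloxy)ethyl]-4-(dimethoxymethyl)-3,4,6-trimethylcyclohex-2-en-1-one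
Conditions: Dess–Martin periodinane, CH2Cl2, rt
Reagents that add atoms: none
Why: Dess–Martin oxidation of the secondary alcohol gives the C4 methyl ketone and removes the epimeric carbinol centre.

**Step 10**
Reactants: 15 (4R,5R,6R)-6-acetyl-5-[2-(benzyloxy)ethyl]-4-(dimethoxymethyl)-3,4,6-trimethylcyclohex-2-en-1-one
Product: 16 (2R,3R,4R,5R,6R)-2-acetyl-3-[2-(benzyloxy)ethyl]-4-(dimethoxymethyl)-5,6-dihydroxy-2,4,5-trimethylcyclohexan-1-one
Conditions: OsO4 (5 mol %), NMO, acetone/H2O, rt to 40 °C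
Reagents that add atoms: N-methylmorpholine N-oxide C[N+]1([O-])CCOCC1; water O (both oxygen atoms are delivered through OsO4, O=[Os](=O)(=O)=O)
Why: Upjohn dihydroxylation of the only alkene; OsO4 should add to the face opposite the pseudoaxial C9 and C5 methyl groups, giving the cis 7β,8β-diol with the C8 methyl α.

**Step 11**
Reactants: 16 (2R,3R,4R,5R,6R)-2-acetyl-3-[2-(benzyloxy)ethyl]-4-(dimethoxymethyl)-5,6-dihydroxy-2,4,5-trimethylcyclohexan-1-one
Product: 17 (1R,2R,3R,4R,5R)-5-acetyl-4-[2-(benzyloxy)ethyl]-3-(dimethoxymethyl)-2-hydroxy-2,3,5-trimethyl-6-oxocyclohexyl 2-methylpropanoate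
Conditions: i-PrCOCl, pyridine, DMAP (cat.), CH2Cl2, 0 °C
Reagents that add atoms: isobutyryl chloride CC(C)C(=O)Cl
Why: Acylation of the secondary α-ketol hydroxyl at C7; the tertiary C8 hydroxyl is too hindered to react under these conditions.

**Step 12**
Reactants: 17 (1R,2R,3R,4R,5R)-5-acetyl-4-[2-(benzyloxy)ethyl]-3-(dimethoxymethyl)-2-hydroxy-2,3,5-trimethyl-6-oxocyclohexyl 2-methylpropanoate
Product: 18 (1S,2R,3R,4R,5S,6R)-5-acetyl-4-[2-(benzyloxy)ethyl]-3-(dimethoxymethyl)-2,6-dihydroxy-2,3,5-trimethylcyclohexyl 2-methylpropanoate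
Conditions: Me4NBH(OAc)3, MeCN/AcOH, −20 °C
Reagents that add atoms: none
Why: Evans–Saksena directed reduction: the axial 8β-hydroxyl binds boron and delivers hydride to the β-face of the C6 ketone, which should give the equatorial 6α-alcohol (anti to the 8-OH) and leave the C4 ketone, which has no β-hydroxyl, untouched.

**Step 13**
Reactants: 18 (1S,2R,3R,4R,5S,6R)-5-acetyl-4-[2-(benzyloxy)ethyl]-3-(dimethoxymethyl)-2,6-dihydroxy-2,3,5-trimethylcyclohexyl 2-methylpropanoate
Product: 19 (1S,2R,3R,4R,5S,6R)-6-acetoxy-5-acetyl-4-[2-(benzyloxy)ethyl]-3-(dimethoxymethyl)-2-hydroxy-2,3,5-trimethylcyclohexyl 2-methylpropanoate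
Conditions: Ac2O, pyridine, DMAP (cat.), CH2Cl2, 0 °C to rt
Reagents that add atoms: acetic anhydride CC(=O)OC(C)=O
Why: DMAP-catalysed acetylation of the secondary 6-hydroxyl; the tertiary alcohol should stay free and prompt acylation prevents migration of the neighbouring isobutyrate.

**Step 14**
Reactants: 19 (1S,2R,3R,4R,5S,6R)-6-acetoxy-5-acetyl-4-[2-(benzyloxy)ethyl]-3-(dimethoxymethyl)-2-hydroxy-2,3,5-trimethylcyclohexyl 2-methylpropanoate
Product: 20 (1S,2R,3R,4R,5S,6R)-6-acetoxy-5-acetyl-3-(dimethoxymethyl)-2-hydroxy-4-(2-hydroxyethyl)-2,3,5-trimethylcyclohexyl 2-methylpropanoate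
Conditions: H2 (1 atm), Pd/C, EtOAc, rt
Reagents that add atoms: none
Why: Hydrogenolysis of the benzyl ether; no alkene is present at this stage and the ketone, esters and acetal are inert.

**Step 15**
Reactants: 20 (1S,2R,3R,4R,5S,6R)-6-acetoxy-5-acetyl-3-(dimethoxymethyl)-2-hydroxy-4-(2-hydroxyethyl)-2,3,5-trimethylcyclohexyl 2-methylpropanoate
Product: 21 2-[(1R,2R,3R,4S,5R,6S)-5-acetoxy-6-acetyl-2-(dimethoxymethyl)-3-hydroxy-2,3,6-trimethyl-4-(2-methylpropanoyloxy)cyclohexyl]acetic acid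
Conditions: TEMPO (20 mol %), PhI(OAc)2, MeCN/H2O (1:1), rt
Reagents that add atoms: water O
Why: TEMPO/PhI(OAc)2 oxidation of the primary alcohol through the aldehyde hydrate to the carboxylic acid; the tertiary alcohol and the acetal should not react.

**Step 16**
Reactants: 21 2-[(1R,2R,3R,4S,5R,6S)-5-acetoxy-6-acetyl-2-(dimethoxymethyl)-3-hydroxy-2,3,6-trimethyl-4-(2-methylpropanoyloxy)cyclohexyl]acetic acid; 22 triphenyl(vinyl)phosphonium bromide
Product: 25 (1R,2S,3R,4R,4aS,8aR)-1-acetoxy-4-(dimethoxymethyl)-3-hydroxy-3,4,8,8a-tetramethyl-1,2,3,4,4a,5,6,8a-octahydronaphthalen-2-yl 2-methylpropanoate, via primary alkyl radical 23 (not isolated), via phosphonium ylide 24 (not isolated)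
Conditions: 22 (1.5 equiv), [Ir(dF(CF3)ppy)2(dtbbpy)]PF6 (2 mol %), Cs2CO3 (1.5 equiv), DMF, blue LEDs, rt; then 50 °C
Reagents that add atoms: none
Why: Proposed new method: the cesium carboxylate of 21 is oxidized by the photoexcited trivalent iridium complex and loses CO2 to give primary radical 23 at C1, which adds to the unsubstituted terminus of 22 (forming C1–C2); the α-phosphonio radical is then reduced by the divalent iridium species to ylide 24 (radical-polar crossover that closes the photocatalytic cycle), and 24 undergoes intramolecular Wittig olefination with the C4 acetyl carbonyl (forming C3=C4) with loss of Ph3PO. The closest known reaction types are the Schweizer cycloalkene annulation (anionic Michael addition of a keto-malonate to vinyltriphenylphosphonium bromide followed by intramolecular Wittig reaction) and photoredox decarboxylative Giese additions that end by reduction of the adduct radical to a carbanion. Ring A closes by 6-exo-trig addition of the ylide carbon C3 to the ketone carbon C4 through a ring-fused oxaphosphetane, whose collapse can only give the endocyclic cis C3=C4 bond. No new stereocentre is formed; the trans ring fusion is inherited from the trans-diequatorial C5–C4 and C10–C1 bonds fixed in step 8. The step needs chemoselectivity of the ylide for the ketone and of the radical for intermolecular addition: C11 is masked as an acetal so the C4 ketone is the only ketone or aldehyde, the ester carbonyls would need eight- or nine-membered transition states, and the strongly electron-poor acceptor used in excess should outrun 1,5-hydrogen transfer from the C18 methyl group. Running the reaction on the fully deprotonated carboxylate leaves no acid strong enough to quench 24 irreversibly, and warming is meant to complete the Wittig closure at the hindered neopentyl ketone.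

**Step 17**
Reactants: 25 (1R,2S,3R,4R,4aS,8aR)-1-acetoxy-4-(dimethoxymethyl)-3-hydroxy-3,4,8,8a-tetramethyl-1,2,3,4,4a,5,6,8a-octahydronaphthalen-2-yl 2-methylpropanoate
Product: 26 (1R,2S,3R,4R,4aS,8aR)-1-acetoxy-4-formyl-3-hydroxy-3,4,8,8a-tetramethyl-1,2,3,4,4a,5,6,8a-octahydronaphthalen-2-yl 2-methylpropanoate
Conditions: PPTS (cat.), acetone/H2O (10:1), 50 °C
Reagents that add atoms: water O
Why: Mild acid hydrolysis of the dimethyl acetal to the neopentyl aldehyde; the esters, the tertiary alcohol and the trisubstituted alkene should tolerate PPTS, and the β-hydroxy aldehyde is kept away from base.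

**Step 18**
Reactants: 26 (1R,2S,3R,4R,4aS,8aR)-1-acetoxy-4-formyl-3-hydroxy-3,4,8,8a-tetramethyl-1,2,3,4,4a,5,6,8a-octahydronaphthalen-2-yl 2-methylpropanoate
Product: 27 (1R,2S,3R,4R,4aS,8aR)-1-acetoxy-3-hydroxy-3,4,8,8a-tetramethyl-4-[(E)-2-(4,4,5,5-tetramethyl-1,3,2-dioxaborolan-2-yl)ethenyl]-1,2,3,4,4a,5,6,8a-octahydronaphthalen-2-yl 2-methylpropanoate
Conditions: CrCl2, Cl2CHBpin, LiI, THF, rt
Reagents that add atoms: 2-(dichloromethyl)-4,4,5,5-tetramethyl-1,3,2-dioxaborolane ClC(Cl)B1OC(C)(C)C(C)(C)O1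
Why: Takai–Utimoto boron olefination should convert the hindered aldehyde into the E-alkenylboronate under non-basic conditions that avoid retro-aldol cleavage; the E geometry comes from the anti elimination of the chromium alkoxide.

**Step 19**
Reactants: 27 (1R,2S,3R,4R,4aS,8aR)-1-acetoxy-3-hydroxy-3,4,8,8a-tetramethyl-4-[(E)-2-(4,4,5,5-tetramethyl-1,3,2-dioxaborolan-2-yl)ethenyl]-1,2,3,4,4a,5,6,8a-octahydronaphthalen-2-yl 2-methylpropanoate; 28 4-bromofuran-2(5H)-one
Product: 29 (1R,2S,3R,4R,4aS,8aR)-1-acetoxy-3-hydroxy-3,4,8,8a-tetramethyl-4-[(E)-2-(5-oxo-2,5-dihydrofuran-3-yl)ethenyl]-1,2,3,4,4a,5,6,8a-octahydronaphthalen-2-yl 2-methylpropanoate (target, CNP0207114.1)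
Conditions: Pd(dppf)Cl2 (5 mol %), K3PO4, THF/H2O, 40 °C
Reagents that add atoms: none
Why: Suzuki–Miyaura coupling of the alkenylboronate with the β-bromobutenolide should form C12–C13 with retention of the E geometry; no stereocentre is touched.

**Compound list**
1 | 3-(benzyloxy)propanal | O=CCCOCc1ccccc1 | starting material
2 | (triphenylphosphoranylidene)acetaldehyde | O=CC=P(c1ccccc1)(c1ccccc1)c1ccccc1 | starting material
3 | (E)-5-(benzyloxy)pent-2-enal | O=C/C=C/CCOCc1ccccc1 | intermediate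
4 | tert-butyl 3-oxobutanoate | CC(=O)CC(=O)OC(C)(C)C | starting material
5 | tert-butyl (3S)-2-acetyl-3-[2-(benzyloxy)ethyl]-5-oxopentanoate (C2 epimers; Michael adduct) | CC(=O)C(C(=O)OC(C)(C)C)[C@@H](CCOCc1ccccc1)CC=O | intermediate
6 | (5R)-5-[2-(benzyloxy)ethyl]cyclohex-2-en-1-one | C1=CC(=O)C[C@@H](CCOCc2ccccc2)C1 | intermediate
7 | (5R,6R)-5-[2-(benzyloxy)ethyl]-6-methylcyclohex-2-en-1-one | C1=CC(=O)[C@H](C)[C@@H](CCOCc2ccccc2)C1 | intermediate
8 | {[(3R)-3-[2-(benzyloxy)ethyl]-2-methylcyclohexa-1,5-dien-1-yl]oxy}trimethylsilane (silyl dienol ether) | C1=CC(O[Si](C)(C)C)=C(C)[C@@H](CCOCc2ccccc2)C1 | intermediate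
9 | (5R,6S)-5-[2-(benzyloxy)ethyl]-6-(dimethoxymethyl)-6-methylcyclohex-2-en-1-one | C1=CC(=O)[C@](C)(C(OC)OC)[C@@H](CCOCc2ccccc2)C1 | intermediate
10 | (5R,6R)-5-[2-(benzyloxy)ethyl]-6-(dimethoxymethyl)-1,6-dimethylcyclohex-2-en-1-ol (C1 epimers) | C1=CC(C)(O)[C@](C)(C(OC)OC)[C@@H](CCOCc2ccccc2)C1 | intermediate
11 | (4R,5S)-5-[2-(benzyloxy)ethyl]-4-(dimethoxymethyl)-3,4-dimethylcyclohex-2-en-1-one | O=C1C=C(C)[C@](C)(C(OC)OC)[C@@H](CCOCc2ccccc2)C1 | intermediate
12 | (4R,5S,6S)-5-[2-(benzyloxy)ethyl]-4-(dimethoxymethyl)-3,4,6-trimethylcyclohex-2-en-1-one | O=C1C=C(C)[C@](C)(C(OC)OC)[C@@H](CCOCc2ccccc2)[C@@H]1C | intermediate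
13 | acetaldehyde | CC=O | starting material
14 | (4R,5R,6R)-5-[2-(benzyloxy)ethyl]-4-(dimethoxymethyl)-6-(1-hydroxyethyl)-3,4,6-trimethylcyclohex-2-en-1-one (carbinol epimers) | O=C1C=C(C)[C@](C)(C(OC)OC)[C@@H](CCOCc2ccccc2)[C@]1(C)C(C)O | intermediate
15 | (4R,5R,6R)-6-acetyl-5-[2-(benzyloxy)ethyl]-4-(dimethoxymethyl)-3,4,6-trimethylcyclohex-2-en-1-one | O=C1C=C(C)[C@](C)(C(OC)OC)[C@@H](CCOCc2ccccc2)[C@]1(C)C(C)=O | intermediate
16 | (2R,3R,4R,5R,6R)-2-acetyl-3-[2-(benzyloxy)ethyl]-4-(dimethoxymethyl)-5,6-dihydroxy-2,4,5-trimethylcyclohexan-1-one | O=C1[C@H](O)[C@](C)(O)[C@](C)(C(OC)OC)[C@@H](CCOCc2ccccc2)[C@]1(C)C(C)=O | intermediate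
17 | (1R,2R,3R,4R,5R)-5-acetyl-4-[2-(benzyloxy)ethyl]-3-(dimethoxymethyl)-2-hydroxy-2,3,5-trimethyl-6-oxocyclohexyl 2-methylpropanoate | O=C1[C@H](OC(=O)C(C)C)[C@](C)(O)[C@](C)(C(OC)OC)[C@@H](CCOCc2ccccc2)[C@]1(C)C(C)=O | intermediate
18 | (1S,2R,3R,4R,5S,6R)-5-acetyl-4-[2-(benzyloxy)ethyl]-3-(dimethoxymethyl)-2,6-dihydroxy-2,3,5-trimethylcyclohexyl 2-methylpropanoate | O[C@H]1[C@H](OC(=O)C(C)C)[C@](C)(O)[C@](C)(C(OC)OC)[C@@H](CCOCc2ccccc2)[C@]1(C)C(C)=O | intermediate
19 | (1S,2R,3R,4R,5S,6R)-6-acetoxy-5-acetyl-4-[2-(benzyloxy)ethyl]-3-(dimethoxymethyl)-2-hydroxy-2,3,5-trimethylcyclohexyl 2-methylpropanoate | CC(=O)O[C@H]1[C@H](OC(=O)C(C)C)[C@](C)(O)[C@](C)(C(OC)OC)[C@@H](CCOCc2ccccc2)[C@]1(C)C(C)=O | intermediate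
20 | (1S,2R,3R,4R,5S,6R)-6-acetoxy-5-acetyl-3-(dimethoxymethyl)-2-hydroxy-4-(2-hydroxyethyl)-2,3,5-trimethylcyclohexyl 2-methylpropanoate | CC(=O)O[C@H]1[C@H](OC(=O)C(C)C)[C@](C)(O)[C@](C)(C(OC)OC)[C@@H](CCO)[C@]1(C)C(C)=O | intermediate
21 | 2-[(1R,2R,3R,4S,5R,6S)-5-acetoxy-6-acetyl-2-(dimethoxymethyl)-3-hydroxy-2,3,6-trimethyl-4-(2-methylpropanoyloxy)cyclohexyl]acetic acid | CC(=O)O[C@H]1[C@H](OC(=O)C(C)C)[C@](C)(O)[C@](C)(C(OC)OC)[C@@H](CC(=O)O)[C@]1(C)C(C)=O | intermediate
22 | triphenyl(vinyl)phosphonium bromide | C=C[P+](c1ccccc1)(c1ccccc1)c1ccccc1.[Br-] | starting material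
23 | primary alkyl radical at C1 formed from 21 by decarboxylation | CC(=O)O[C@H]1[C@H](OC(=O)C(C)C)[C@](C)(O)[C@](C)(C(OC)OC)[C@@H]([CH2])[C@]1(C)C(C)=O | intermediate
24 | phosphonium ylide (C1–C2 formed, ylide carbon C3) | CC(=O)O[C@H]1[C@H](OC(=O)C(C)C)[C@](C)(O)[C@](C)(C(OC)OC)[C@@H](CC[CH-][P+](c2ccccc2)(c2ccccc2)c2ccccc2)[C@]1(C)C(C)=O | intermediate
25 | (1R,2S,3R,4R,4aS,8aR)-1-acetoxy-4-(dimethoxymethyl)-3-hydroxy-3,4,8,8a-tetramethyl-1,2,3,4,4a,5,6,8a-octahydronaphthalen-2-yl 2-methylpropanoate | CC(=O)O[C@H]1[C@H](OC(=O)C(C)C)[C@](C)(O)[C@](C)(C(OC)OC)[C@H]2CCC=C(C)[C@]12C | intermediate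
26 | (1R,2S,3R,4R,4aS,8aR)-1-acetoxy-4-formyl-3-hydroxy-3,4,8,8a-tetramethyl-1,2,3,4,4a,5,6,8a-octahydronaphthalen-2-yl 2-methylpropanoate | CC(=O)O[C@H]1[C@H](OC(=O)C(C)C)[C@](C)(O)[C@](C)(C=O)[C@H]2CCC=C(C)[C@]12C | intermediate
27 | (1R,2S,3R,4R,4aS,8aR)-1-acetoxy-3-hydroxy-3,4,8,8a-tetramethyl-4-[(E)-2-(4,4,5,5-tetramethyl-1,3,2-dioxaborolan-2-yl)ethenyl]-1,2,3,4,4a,5,6,8a-octahydronaphthalen-2-yl 2-methylpropanoate | CC(=O)O[C@H]1[C@H](OC(=O)C(C)C)[C@](C)(O)[C@](C)(/C=C/B2OC(C)(C)C(C)(C)O2)[C@H]2CCC=C(C)[C@]12C | intermediate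
28 | 4-bromofuran-2(5H)-one | O=C1C=C(Br)CO1 | starting material
29 | (1R,2S,3R,4R,4aS,8aR)-1-acetoxy-3-hydroxy-3,4,8,8a-tetramethyl-4-[(E)-2-(5-oxo-2,5-dihydrofuran-3-yl)ethenyl]-1,2,3,4,4a,5,6,8a-octahydronaphthalen-2-yl 2-methylpropanoate | CC(=O)O[C@H]1[C@H](OC(=O)C(C)C)[C@](C)(O)[C@](C)(/C=C/C2=CC(=O)OC2)[C@H]2CCC=C(C)[C@]12C | target

**Step count and risks**
Total step count: 19. Longest linear sequence: 19 steps (1 to 29); compounds 2, 4, 13, 22 and 28 are commercial partners.

Steps most likely to fail: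

1. Step 16 (proposed new method). The excited photocatalyst may be quenched unproductively by bromide, the ylide may be protonated irreversibly, or carbonyl addition at the neopentyl ketone may be too slow, so that the radical or the phosphonium salt decomposes instead of closing ring A. Fallback by known reactions, from 21 back to 25: one-pot Barton decarboxylative iodination (2-mercaptopyridine N-oxide, DCC; then CHI3, hν) through the thiohydroxamate ester F1 to the primary iodide F2; Keck radical allylation (allyltributylstannane, AIBN, 80 °C) to the but-3-enyl ketone F3; Takai–Lombardo methylenation of the methyl ketone (Zn, CH2Br2, TiCl4) to the isopropenyl diene F4; ring-closing metathesis with the second-generation Grubbs catalyst then forms the trisubstituted C3=C4 bond and returns to 25.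

2. Step 10. Osmylation of the hindered, electron-poor trisubstituted enone may be slow, with erosion of facial selectivity and cleavage of the 1,3-diketone on long exposure to the aqueous oxidant. Fallback that makes the alkene electron-rich first, from 14 back to 19: silylation (TESOTf, 2,6-lutidine) to the silyl ether F5; Luche reduction (NaBH4, CeCl3, MeOH, −78 °C; axial hydride attack anti to the pseudoaxial C5 methyl) to the 6α-allylic alcohol F6; acetylation to the allylic acetate F7; OsO4/NMO dihydroxylation, anti to the allylic acetate and to the axial C9 methyl, to the diol F8; isobutyrylation of the secondary 7-hydroxyl to the diester F9; removal of the silyl group (HF·pyridine) to the secondary alcohol F10; Dess–Martin oxidation of F10 gives 19.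

3. Step 4. Bond formation at the fully substituted enol ether carbon may lose out to simple desilylation, or facial selectivity at C9 may be poor. Fallback by enolate aldol chemistry, from 7 back to 9: LDA then gaseous formaldehyde (−78 °C) to the hydroxymethyl ketone F11, with the electrophile again anti to the C10 arm; Dess–Martin oxidation to the keto aldehyde F12; chemoselective acetalization of the aldehyde (HC(OMe)3, MeOH, PPTS, rt) gives 9.

**Further compounds**
F1 | step 16 | 2-thioxopyridin-1(2H)-yl ester (Barton ester) of acid 21 | CC(=O)O[C@H]1[C@H](OC(=O)C(C)C)[C@](C)(O)[C@](C)(C(OC)OC)[C@@H](CC(=O)On2ccccc2=S)[C@]1(C)C(C)=O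
F2 | step 16 | primary iodide (iodomethyl group on C10) | CC(=O)O[C@H]1[C@H](OC(=O)C(C)C)[C@](C)(O)[C@](C)(C(OC)OC)[C@@H](CI)[C@]1(C)C(C)=O
F3 | step 16 | but-3-enyl ketone | CC(=O)O[C@H]1[C@H](OC(=O)C(C)C)[C@](C)(O)[C@](C)(C(OC)OC)[C@@H](CCC=C)[C@]1(C)C(C)=O
F4 | step 16 | isopropenyl but-3-enyl diene | CC(=O)O[C@H]1[C@H](OC(=O)C(C)C)[C@](C)(O)[C@](C)(C(OC)OC)[C@@H](CCC=C)[C@]1(C)C(C)=C
F5 | step 10 | triethylsilyl ether of aldol 14 | O=C1C=C(C)[C@](C)(C(OC)OC)[C@@H](CCOCc2ccccc2)[C@]1(C)C(C)O[Si](CC)(CC)CC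
F6 | step 10 | 6α-allylic alcohol | O[C@H]1C=C(C)[C@](C)(C(OC)OC)[C@@H](CCOCc2ccccc2)[C@]1(C)C(C)O[Si](CC)(CC)CC
F7 | step 10 | 6α-allylic acetate | CC(=O)O[C@H]1C=C(C)[C@](C)(C(OC)OC)[C@@H](CCOCc2ccccc2)[C@]1(C)C(C)O[Si](CC)(CC)CC
F8 | step 10 | 6α-acetoxy-7β,8β-diol | CC(=O)O[C@H]1[C@H](O)[C@](C)(O)[C@](C)(C(OC)OC)[C@@H](CCOCc2ccccc2)[C@]1(C)C(C)O[Si](CC)(CC)CC
F9 | step 10 | 6α-acetate 7β-isobutyrate silyl ether | CC(=O)O[C@H]1[C@H](OC(=O)C(C)C)[C@](C)(O)[C@](C)(C(OC)OC)[C@@H](CCOCc2ccccc2)[C@]1(C)C(C)O[Si](CC)(CC)CC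
F10 | step 10 | C4 secondary alcohol | CC(=O)O[C@H]1[C@H](OC(=O)C(C)C)[C@](C)(O)[C@](C)(C(OC)OC)[C@@H](CCOCc2ccccc2)[C@]1(C)C(C)O
F11 | step 4 | (5R,6S)-5-[2-(benzyloxy)ethyl]-6-(hydroxymethyl)-6-methylcyclohex-2-en-1-one | C1=CC(=O)[C@](C)(CO)[C@@H](CCOCc2ccccc2)C1
F12 | step 4 | (1S,6R)-6-[2-(benzyloxy)ethyl]-1-methyl-2-oxocyclohex-3-ene-1-carbaldehyde | C1=CC(=O)[C@](C)(C=O)[C@@H](CCOCc2ccccc2)C1
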